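The readings were generated by integration for an exercise, and the scatter is random.

Grey, violet, ochre and red each hold a small charge of reagent, 0.500 equiv, half of what the west run had, on 2.5 M of substrate, and you want to know how much target stands at the end.

| setting | east | west | grey | violet | ochre | red |
|---|---|---|---|---|---|---|
| substrate | 2.5 M | 2.5 M | 2.5 M | 2.5 M | 2.5 M | 2.5 M |
| reagent | 0.25 equiv | 1 equiv | 0.500 equiv | 0.500 equiv | 0.500 equiv | 0.500 equiv |
| temperature | −45 °C | −20 °C |  | 0 °C | −40 °C | −20 °C |
| remark | run made earlier | run made earlier | at −40 °C until 20 h, from then on at 0 °C |  |  |  |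
| time |  |  | 30 h | 30 h | 30 h | 30 h |

- east (time / h: target / %): 25.0: 1.1; 50.0: 0; 72.0: 0.3; 96.0: 0.3; 120: 0; 144: 0.3; 192: 0.2
- west (time / h: target / %): 4.00: 22.5; 5.00: 25.3; 8.00: 30.5; 15.0: 29.9; 20.0: 29.1; 30.0: 27.0; 60.0: 22.0

(standard deviation of a reading: 0.5 percentage points)

* the best flask by amount of target, in percent of the substrate charged; "all alike" if 1.5 percentage points covers them all (grey / violet / ochre / red / all alike)
* amount of target at the end, in percent of the substrate charged, grey
* amount of target at the end, in percent of the substrate charged, violet
* amount of target at the end, in percent of the substrate charged, ochre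
* amount of target at the end, in percent of the substrate charged, red

- a reading or a percentage of target counts all its forms, free or not

The west run climbs to 30.5% at 8.00 h and then sinks. From 15.0 h to 60.0 h its target falls from 29.9% to 22.0%, which reads as 0.00682 h⁻¹. Call this f, the fade rate: the share of the standing target lost each hour after the peak in the west run at −20 °C, a pseudo-first-order constant.

Red has west's temperature and substrate, so red is the flask you can reckon. My guess is that peak height follows reagent, which puts red's peak at 15.2%. Taking f unchanged for red, the fade is then a small correction: from 8.00 h to 30 h it takes 2.3 percentage points, leaving 13.0% for red.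

The weak link is the time of the peak, since less reagent might mean a slower rise. At west's opening pace, 22.5% in 4.00 h, a straight line reaches its peak reading in 5.42 h, though the readings bend and get there later. If rate and height both follow reagent, red keeps west's clock, and both that time and 8.00 h are shorter than 30 h, so I keep the correction. West was run at −20 °C and gives no fade at 0 °C, so for grey and violet I commit to no number, noting that grey stands at 0 °C for 10.0 h against violet's 30 h.

The forecast names red as best, with grey 9%, violet 5%, ochre 1% and red 12%, which is below my figure for red. Of grey it says “then forms quickly and decays”.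

The flasks give grey 16.2%, violet 7.24%, ochre 2.66% and red 12.9%, so grey is best.

    reagent + target ⇌ idle adduct, settled at all times (K = 0.820 L mol⁻¹, ΔH = 24.0 kJ mol⁻¹)
    substrate + reagent ⇌ target (K = 0.210 L mol⁻¹, k = 1.20 × 10⁻⁵ L mol⁻¹ s⁻¹, Ea = 70.0 kJ mol⁻¹, ΔH = 60.0 kJ mol⁻¹)
    reagent ⇌ dormant form (K = 1.30, k = 1.80 × 10⁻⁶ s⁻¹, Ea = 95.0 kJ mol⁻¹, ΔH = −47.0 kJ mol⁻¹)
    substrate + target → side product (k = 2.90 × 10⁻⁶ L mol⁻¹ s⁻¹, Ea = 65.0 kJ mol⁻¹)
    (constants at −20 °C)

Red lands at 12.9% against my 13.0%; the forecast and the flask part at grey. Grey held 2.47% of target and 93.4% of its reagent at the change of temperature, then in the warm hours reagent fell to 14.7% while target rose to 16.2% and side product to 40.7%. Violet held 12.7% of target at 15.0 h, then faded on average at 0.0372 h⁻¹ up to 30 h, 5.45 times the f read in west, while side product reached 67.8%.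

In a neighbour flask, the ochre recipe at −15 °C, the same peak and f taken unchanged from −20 °C give 13.0% again. The computed flask holds 12.8% at 30 h, close to that figure.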